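## The problem

CNP0152348.0 has no stereocentres, so nothing has to be set or relayed; the difficulty is purely positional. A 6-ethyl-4-hydroxy-5-methyl-2-pyranone (ring A) is tied through one methylene carbon, from its C3, to C1′ of a fully substituted phloroglucinol (ring B: C2′ OH, C3′ prenyl, C4′ OH, C5′ isobutyryl, C6′ OH). Six different substituents must be placed on ring B in one fixed order, and the bridge must join two different enolic partners without giving either symmetrical dimer. The sensitive parts are:

- the prenyl group, which closes onto a flanking phenol under protic or Lewis acid and reacts with electrophilic halogen;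
- the electron-rich trihydroxyarene, which is easily oxidised;
- the bridge, which can be released again as a quinone methide under heat, acid or base;
- the pyranone lactone, which opens with hard nucleophiles.

The feature that the plan exploits is the pair C5′/C6′: a ketone and a hydroxyl on adjacent ring carbons are what results when a carboxylic acid is added across an aryne. The C5′–C6′ aryne is usefully unsymmetrical, because C5′ has the oxygen-bearing C4′ as neighbour while C6′ is flanked by C1′, which carries only hydrogen at that stage. Oxygen should therefore add to C6′ and the acyl group should end on C5′, and C1′ is left as the only ring-B carbon available for the bridge.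

## Retrosynthesis

**Bridge.** Target 27 is cut at both bonds of the bridge carbon, C1′–CH2 and CH2–C3. This gives the acylphloroglucinol 18, the pyranone 23 and a one-carbon electrophile, dimethyl(methylidene)ammonium iodide 24. The cut is preferred to any cut inside ring A because the two halves are of similar size and are made independently. Position is not in question: 18 has exactly one unsubstituted ring carbon and 23 exactly one nucleophilic carbon. The forward reaction must give the mixed product and not a symmetrical dimer. The methylene is therefore fixed first on the valuable half as Mannich base 25 and released as quinone methide 26 only in the presence of an excess of the cheap half 23.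

**Deprotection.** 18 is traced to its bis(methoxymethyl) ether 17 (two O–CH2 bonds). The acetal groups serve earlier as directing groups for metalation and keep C2′–O and C4′–O out of the aryne chemistry. They are removed before bridging, so that the only acid treatment of the route falls on a small ketone and not on the bridged product, whose methylene can migrate in acid. The forward step must trap the methoxymethyl cation before it reaches C1′.

**Key cut.** 17 is cut at C5′–C(acyl) and C6′–O, leading to isobutyric acid 15 and aryne 16, to be released from silyl triflate 14. Two neighbouring options were weighed: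

- A Friedel–Crafts or Fries acylation would need Lewis acids that strip the acetals and cyclise the prenyl group.
- Direct acylation and C-prenylation of 1 would reach 18 in far fewer steps, but the prenylation is unselective between oxygen and carbon and between one and two alkyl groups.

The aryne cut is longer, but it removes the ketone and the phenol oxygen in one operation, takes the whole acyl group from the acid itself, and introduces every substituent once at a dictated position. The forward reaction must add oxygen at C6′ and not C5′, and must transfer the acyl group to carbon before the aryl anion is protonated.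

**Aryne precursor.** 14 is cut at C–Si and O–S, back through the ortho-silyl carbamate 12 to carbamate 8 and phenol 7. The N-isopropyl carbamate directs lithiation to the carbon between itself and an acetal ether. It also leaves under mild base, so that phenoxide 13 is triflated in the same flask. The two carbons ortho to the carbamate in 8 are equivalent, so silylation has no regiochemical choice.

**Prenyl group.** 7 is cut at the C3′–CH2 bond, via silyl ether 6, to aryllithium 5 and prenyl bromide 4. The carbon between the two acetal ethers of 3 is the most readily lithiated ring position, so the prenyl group is brought in there before the carbamate exists. The third oxygen is masked as a triisopropylsilyl ether, which neither directs lithiation nor reacts with n-BuLi and is removed by fluoride. 3 comes from 2 and this from phloroglucinol 1. The statistical double alkylation of 1 is the only unselective event of the route and falls on the cheapest material.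

**Pyranone.** 23 is cut at the lactone bond O1–C2 to diketo ester 22, and 22 at C5–C6 (pyranone numbering) to dianion 21 of methyl 3-oxopentanoate 19 and Weinreb amide 20. All ring atoms and both alkyl groups come from two commercial pieces; the forward steps are a γ-acylation and a lactonisation.

## Roads not taken

Alternative 1: Ring A is cut at C4–C5 and O1–C2, back to the arylmethylmalonyl dichloride A1 (ring B and bridge complete, phenols as allyl ethers) and the silyl enol ether A2, trimethyl(pent-2-en-3-yloxy)silane.

- Forward key step: A2 is C-acylated by one acid chloride, and the enol oxygen of the new ketone closes on the second, giving the tri-O-allyl pyranone A3 in one operation.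
- Merits: the bridge carbon is part of a malonate from the start and cannot be redistributed. The allyl ethers would be removed by zerovalent palladium without acid. In that respect this road is better than the chosen one.
- Weak points: substituted malonyl dichlorides lose HCl to chlorocarbonyl ketenes and tend to give O-acylation and two-to-one products. The HCl set free meets a prenyl group. Making A1 requires a benzylic electrophile on a hexasubstituted electron-rich ring, itself a quinone methide precursor.
- Comparison: the chosen plan sets against the acid-free deprotection that its acid step is run on 17, before any bridge exists. Ring A is made apart in two steps and attached last, so the expensive arene is not carried through ring construction. Alternative 1 also does not say how ring B gets its substitution pattern, which is the question the aryne step answers.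

Alternative 2: Bonds C3–C4 and O1–C2 of ring A are cut. C2, C3 and the bridge carbon are held in the silyl ketene acetal A4, a 2-silyloxy-4H-chromene fused to ring B through O6′.

- Forward key step: A4 is heated with dioxinone A5, which releases acylketene A6. The ketene adds to the ketene acetal, the acyl oxygen closes on C2, and the orthoester-like C2 expels the phenoxide. This opens the lactone and gives A7 with C6′–OH free.
- Merits: no formaldehyde-level electrophile is used, so there is no cross-coupling problem. The ring is built under neutral thermal conditions, and the ring switch unmasks one phenol by itself.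
- Weak points: A4 requires enolising a lactone beside an aryl isopropyl ketone. The orthoester carbon has two exits, loss of aryloxide (wanted) or loss of silanolate (which keeps a fused chromenopyranone). The lactone needs two more C–C bonds at C1′ of a finished ring B. A7 still needs acid to lose its acetals with the bridge in place.
- Comparison: this road is better in bridging certainty. The chosen plan is shorter after 17 (two steps to 27), rests on reaction types with closer precedent, and keeps acid away from the bridged compound.

Alternative 3: Only O1–C2 is cut. The open-chain diketo ester A8, with the ring-B benzyl group at C2, is folded to the tris(methoxymethyl) ether A9.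

- Forward key step: DBU in hot toluene enolises A8 and the terminal enol oxygen attacks the methyl ester.
- Merits: the closure is the same lactonisation the chosen plan uses for 23 (step 11), so it is equally reliable, and the bridge is fixed by C-alkylation.
- Weak points: A8 must be assembled from a benzylic halide of a hexasubstituted electron-rich arene, an unstable electrophile. A 3,5-diketo ester can be alkylated at C2 or C4. Three acetals must be removed in acid at the end with the bridge present.
- Comparison: equal in ring closure and free of homodimer risk, but linear on the arene. The chosen plan avoids the benzylic halide by using Mannich base 25 as its stable equivalent.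

Key step: step 8

Remark on the chemistry: ring B keeps the atom numbers of the target (C1′ to C6′) at every stage. Compound 22 is drawn as the triketo tautomer; its C4 stereocentre is racemic and disappears in step 11.

## Route

Step 1
Reactants: 1 phloroglucinol (benzene-1,3,5-triol)
Product: 2 3,5-bis(methoxymethoxy)phenol
Conditions: MOMCl (2.1 equiv), i-Pr2NEt, DMF, 0 °C to rt
Reagents that add atoms: chloromethyl methyl ether (MOMCl), COCCl
Why: Williamson-type O-alkylation of a threefold symmetric triphenol with about two equivalents of chloride is statistical; the bis-ether should be the main component and is separated from mono- and tris-ether by chromatography.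

Step 2
Reactants: 2 3,5-bis(methoxymethoxy)phenol
Product: 3 [3,5-bis(methoxymethoxy)phenoxy]tri(propan-2-yl)silane
Conditions: TIPSCl, imidazole, DMF, rt
Reagents that add atoms: chlorotri(propan-2-yl)silane (TIPSCl), CC(C)[Si](Cl)(C(C)C)C(C)C
Why: Imidazole-promoted O-silylation of the remaining phenol; the triisopropylsilyl ether resists n-BuLi and, unlike the acetal ethers, does not coordinate lithium, which prepares the site selection of step 3.

Step 3
Reactants: 3 [3,5-bis(methoxymethoxy)phenoxy]tri(propan-2-yl)silane; 4 prenyl bromide (1-bromo-3-methylbut-2-ene)
Product: 6 [3,5-bis(methoxymethoxy)-4-(3-methylbut-2-en-1-yl)phenoxy]tri(propan-2-yl)silane, via aryllithium 5 (not isolated)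
Conditions: n-BuLi (1.2 equiv), THF, 0 °C; then CuI (10 mol %), 4, −78 °C to rt
Reagents that add atoms: none
Why: Directed ortho-metalation: the carbon between the two methoxymethyl ethers is chelated from both sides and is lithiated in preference to the carbons next to the bulky, non-coordinating silyl ether; copper-catalysed SN2 alkylation of 5 with the primary allylic bromide gives the linear prenyl arene.

Step 4
Reactants: 6 [3,5-bis(methoxymethoxy)-4-(3-methylbut-2-en-1-yl)phenoxy]tri(propan-2-yl)silane
Product: 7 3,5-bis(methoxymethoxy)-4-(3-methylbut-2-en-1-yl)phenol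
Conditions: Bu4NF, THF, 0 °C
Reagents that add atoms: none
Why: Fluoride-induced Si–O cleavage of an aryl silyl ether; acetals and the trisubstituted alkene are inert to fluoride.

Step 5
Reactants: 7 3,5-bis(methoxymethoxy)-4-(3-methylbut-2-en-1-yl)phenol
Product: 8 3,5-bis(methoxymethoxy)-4-(3-methylbut-2-en-1-yl)phenyl N-(propan-2-yl)carbamate
Conditions: i-PrNCO, Et3N (cat.), CH2Cl2, rt
Reagents that add atoms: isopropyl isocyanate (2-isocyanatopropane), CC(C)N=C=O
Why: Amine-catalysed addition of the phenol to the isocyanate (carbamoylation); the secondary carbamate is the directing group for step 6 and a phenol mask that mild base removes in step 7.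

Step 6
Reactants: 8 3,5-bis(methoxymethoxy)-4-(3-methylbut-2-en-1-yl)phenyl N-(propan-2-yl)carbamate
Product: 12 3,5-bis(methoxymethoxy)-4-(3-methylbut-2-en-1-yl)-2-(trimethylsilyl)phenyl N-(propan-2-yl)carbamate, via N-silyl carbamate 9 (not isolated), via lithiated N-silyl carbamate 10 (not isolated), via C-silylated N-silyl carbamate 11 (not isolated)
Conditions: TBSOTf, TMEDA, Et2O, 0 °C to rt; n-BuLi, TMEDA, −78 °C; TMSCl, −78 °C to rt; brief aq. NaHSO4 work-up at 0 °C
Reagents that add atoms: chlorotrimethylsilane (TMSCl), C[Si](C)(C)Cl
Why: N-Silylation turns the secondary carbamate into a tertiary one, a strong director; directed ortho-metalation at −78 °C takes place at the carbon between carbamate and acetal ether (both such carbons are equivalent), below the temperature of the anionic Fries shift, and TMSCl traps the anion; the N–Si bond is hydrolysed on work-up.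

Step 7
Reactants: 12 3,5-bis(methoxymethoxy)-4-(3-methylbut-2-en-1-yl)-2-(trimethylsilyl)phenyl N-(propan-2-yl)carbamate
Product: 14 3,5-bis(methoxymethoxy)-4-(3-methylbut-2-en-1-yl)-2-(trimethylsilyl)phenyl trifluoromethanesulfonate, via silyl phenol 13 (not isolated)
Conditions: DBU, Et2NH, MeCN, 40 °C; then PhNTf2, rt
Reagents that add atoms: N-phenylbis(trifluoromethanesulfonimide) (PhNTf2), O=S(=O)(N(c1ccccc1)S(=O)(=O)C(F)(F)F)C(F)(F)F
Why: DBU deprotonates the carbamate N–H and the aryloxide leaves by E1cB elimination, Et2NH scavenging the isocyanate as a urea; the phenoxide is then O-sulfonylated by PhNTf2 in the same flask, the standard one-pot conversion of ortho-silylaryl carbamates into aryne precursors.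

Step 8
Reactants: 14 3,5-bis(methoxymethoxy)-4-(3-methylbut-2-en-1-yl)-2-(trimethylsilyl)phenyl trifluoromethanesulfonate; 15 isobutyric acid (2-methylpropanoic acid)
Product: 17 1-[2-hydroxy-4,6-bis(methoxymethoxy)-5-(3-methylbut-2-en-1-yl)phenyl]-2-methylpropan-1-one, via aryne 16 (not isolated)
Conditions: CsF (4 equiv), 15 (1.0 equiv), THF, 125 °C, sealed tube
Reagents that add atoms: none
Why: Fluoride attacks silicon and the aryl anion expels triflate (1,2-elimination) to give aryne 16, whose triple bond lies between C6′ and C5′. The closest known reaction type is the insertion of arynes from ortho-silylaryl triflates into the C–O bond of carboxylic acids, which gives ortho-hydroxyaryl ketones and is regioselective for 3-alkoxyarynes. Caesium isobutyrate adds through oxygen at C6′, the aryne carbon remote from the C4′ acetal oxygen, because the electron-withdrawing C4′–O bond polarises the aryne toward attack at C6′ and stabilises the carbanion that develops at C5′; the C2′ ether and the prenyl group are not on an aryne carbon and bias the addition only weakly. The C5′ anion then attacks the carbonyl of its own ester in a 4-exo-trig closure to a benzoxetene alkoxide, which opens by C–O cleavage to the phenoxide and the ketone, so the net result is bonds C6′–O and C5′–C(acyl). The four-membered ring is transient; no ring is retained and no stereocentre is formed. Besides regiochemistry the step needs acyl transfer to outrun protonation of the C5′ anion, which would stop at the aryl ester; the high temperature, the absence of excess acid and the excess CsF, which holds the proton as bifluoride, are meant to secure this. The acetal ethers and the prenyl group should be spectators in this basic fluoride medium, and the new phenol emerges hydrogen-bonded to the ketone.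

Step 9
Reactants: 17 1-[2-hydroxy-4,6-bis(methoxymethoxy)-5-(3-methylbut-2-en-1-yl)phenyl]-2-methylpropan-1-one
Product: 18 2-methyl-1-[2,4,6-trihydroxy-3-(3-methylbut-2-en-1-yl)phenyl]propan-1-one
Conditions: 3 M aq. HCl, MeOH, rt to 40 °C
Reagents that add atoms: none
Why: Acid-catalysed acetal exchange (transacetalisation) with the solvent; methanol captures the methoxymethyl cation as dimethoxymethane before it can alkylate C1′, and the prenyl group should tolerate the short exposure near room temperature.

Step 10
Reactants: 19 methyl 3-oxopentanoate; 20 N-methoxy-N-methylpropanamide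
Product: 22 methyl 4-methyl-3,5-dioxoheptanoate, via dilithium dienolate 21 (not isolated)
Conditions: LiN(i-Pr)2 (2.2 equiv, commercial solution), THF, 0 °C; 20, −78 to 0 °C; 1 M HCl work-up
Reagents that add atoms: none
Why: Claisen-type γ-acylation of a β-keto ester dianion: the terminal, more basic carbanion of 21 attacks the Weinreb amide and the chelated tetrahedral adduct prevents double addition; the C4 stereocentre of 22 is formed racemic and is lost in step 11.

Step 11
Reactants: 22 methyl 4-methyl-3,5-dioxoheptanoate
Product: 23 6-ethyl-4-hydroxy-5-methyl-2H-pyran-2-one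
Conditions: DBU, PhMe, reflux; dilute HCl work-up
Reagents that add atoms: none
Why: Base-mediated enol lactonisation (6-exo-trig attack of the C5 enol oxygen on the ester) with loss of methanol gives the 4-hydroxy-2-pyranone, the standard closure of 3,5-diketo esters.

Step 12
Reactants: 18 2-methyl-1-[2,4,6-trihydroxy-3-(3-methylbut-2-en-1-yl)phenyl]propan-1-one; 24 dimethyl(methylidene)ammonium iodide (Eschenmoser's salt); 23 6-ethyl-4-hydroxy-5-methyl-2H-pyran-2-one
Product: 27 6-ethyl-4-hydroxy-5-methyl-3-{[2,4,6-trihydroxy-3-(3-methylbut-2-en-1-yl)-5-(2-methylpropanoyl)phenyl]methyl}-2H-pyran-2-one, via Mannich base 25 (not isolated), via quinone methide 26 (not isolated)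
Conditions: 24 (1.0 equiv), MeCN, 0 °C to rt; then 23 (1.5 equiv), NaOAc (1.1 equiv), 60 °C
Reagents that add atoms: none
Why: Mannich aminomethylation at C1′, the only unsubstituted and strongly activated carbon of 18, gives 25; on warming under acetate buffering 25 loses dimethylamine to the ortho-quinone methide 26, which is captured by conjugate addition of C3 of the pyranone, present in excess, and rearomatises to 27. This is the classical Mannich-base route to unsymmetrical methylene-bridged acylphloroglucinols and uses no strong acid, so the prenyl group is not at risk.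

## Compound list

1 | phloroglucinol (benzene-1,3,5-triol) | Oc1cc(O)cc(O)c1 | starting material
2 | 3,5-bis(methoxymethoxy)phenol | COCOc1cc(O)cc(OCOC)c1 | intermediate
3 | [3,5-bis(methoxymethoxy)phenoxy]tri(propan-2-yl)silane | COCOc1cc(OCOC)cc(O[Si](C(C)C)(C(C)C)C(C)C)c1 | intermediate
4 | prenyl bromide (1-bromo-3-methylbut-2-ene) | CC(C)=CCBr | starting material
5 | [2,6-bis(methoxymethoxy)-4-{[tri(propan-2-yl)silyl]oxy}phenyl]lithium | [Li]c1c(OCOC)cc(O[Si](C(C)C)(C(C)C)C(C)C)cc1OCOC | intermediate (not isolated)
6 | [3,5-bis(methoxymethoxy)-4-(3-methylbut-2-en-1-yl)phenoxy]tri(propan-2-yl)silane | COCOc1cc(O[Si](C(C)C)(C(C)C)C(C)C)cc(OCOC)c1CC=C(C)C | intermediate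
7 | 3,5-bis(methoxymethoxy)-4-(3-methylbut-2-en-1-yl)phenol | COCOc1cc(O)cc(OCOC)c1CC=C(C)C | intermediate
8 | 3,5-bis(methoxymethoxy)-4-(3-methylbut-2-en-1-yl)phenyl N-(propan-2-yl)carbamate | CC(C)NC(=O)Oc1cc(OCOC)c(CC=C(C)C)c(OCOC)c1 | intermediate
9 | 3,5-bis(methoxymethoxy)-4-(3-methylbut-2-en-1-yl)phenyl N-[tert-butyl(dimethyl)silyl]-N-(propan-2-yl)carbamate | CC(C)N(C(=O)Oc1cc(OCOC)c(CC=C(C)C)c(OCOC)c1)[Si](C)(C)C(C)(C)C | intermediate (not isolated)
10 | 2-lithio-3,5-bis(methoxymethoxy)-4-(3-methylbut-2-en-1-yl)phenyl N-[tert-butyl(dimethyl)silyl]-N-(propan-2-yl)carbamate | CC(C)N(C(=O)Oc1cc(OCOC)c(CC=C(C)C)c(OCOC)c1[Li])[Si](C)(C)C(C)(C)C | intermediate (not isolated)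
11 | 3,5-bis(methoxymethoxy)-4-(3-methylbut-2-en-1-yl)-2-(trimethylsilyl)phenyl N-[tert-butyl(dimethyl)silyl]-N-(propan-2-yl)carbamate | CC(C)N(C(=O)Oc1cc(OCOC)c(CC=C(C)C)c(OCOC)c1[Si](C)(C)C)[Si](C)(C)C(C)(C)C | intermediate (not isolated)
12 | 3,5-bis(methoxymethoxy)-4-(3-methylbut-2-en-1-yl)-2-(trimethylsilyl)phenyl N-(propan-2-yl)carbamate | CC(C)NC(=O)Oc1cc(OCOC)c(CC=C(C)C)c(OCOC)c1[Si](C)(C)C | intermediate
13 | 3,5-bis(methoxymethoxy)-4-(3-methylbut-2-en-1-yl)-2-(trimethylsilyl)phenol | C[Si](C)(C)c1c(O)cc(OCOC)c(CC=C(C)C)c1OCOC | intermediate (not isolated)
14 | 3,5-bis(methoxymethoxy)-4-(3-methylbut-2-en-1-yl)-2-(trimethylsilyl)phenyl trifluoromethanesulfonate | C[Si](C)(C)c1c(OS(=O)(=O)C(F)(F)F)cc(OCOC)c(CC=C(C)C)c1OCOC | intermediate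
15 | isobutyric acid (2-methylpropanoic acid) | CC(C)C(=O)O | starting material
16 | 3,5-bis(methoxymethoxy)-4-(3-methylbut-2-en-1-yl)benzyne (1,2-didehydrobenzene) | COCOC1=CC#CC(OCOC)=C1CC=C(C)C | intermediate (not isolated)
17 | 1-[2-hydroxy-4,6-bis(methoxymethoxy)-5-(3-methylbut-2-en-1-yl)phenyl]-2-methylpropan-1-one | CC(C)C(=O)c1c(O)cc(OCOC)c(CC=C(C)C)c1OCOC | intermediate
18 | 2-methyl-1-[2,4,6-trihydroxy-3-(3-methylbut-2-en-1-yl)phenyl]propan-1-one | CC(C)C(=O)c1c(O)cc(O)c(CC=C(C)C)c1O | intermediate
19 | methyl 3-oxopentanoate | CCC(=O)CC(=O)OC | starting material
20 | N-methoxy-N-methylpropanamide | CCC(=O)N(C)OC | starting material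
21 | dilithium dienolate of methyl 3-oxopentanoate (1-methoxypenta-1,3-diene-1,3-diolate) | CC=C(O[Li])C=C(O[Li])OC | intermediate (not isolated)
22 | methyl 4-methyl-3,5-dioxoheptanoate (racemic) | CCC(=O)C(C)C(=O)CC(=O)OC | intermediate
23 | 6-ethyl-4-hydroxy-5-methyl-2H-pyran-2-one | CCc1oc(=O)cc(O)c1C | intermediate
24 | dimethyl(methylidene)ammonium iodide (Eschenmoser's salt) | C=[N+](C)C.[I-] | starting material
25 | 1-{3-[(dimethylamino)methyl]-2,4,6-trihydroxy-5-(3-methylbut-2-en-1-yl)phenyl}-2-methylpropan-1-one | CC(C)C(=O)c1c(O)c(CN(C)C)c(O)c(CC=C(C)C)c1O | intermediate (not isolated)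
26 | 3,5-dihydroxy-4-(3-methylbut-2-en-1-yl)-6-methylidene-2-(2-methylpropanoyl)cyclohexa-2,4-dien-1-one | C=C1C(=O)C(C(=O)C(C)C)=C(O)C(CC=C(C)C)=C1O | intermediate (not isolated)
27 | 6-ethyl-4-hydroxy-5-methyl-3-{[2,4,6-trihydroxy-3-(3-methylbut-2-en-1-yl)-5-(2-methylpropanoyl)phenyl]methyl}-2H-pyran-2-one | CCc1oc(=O)c(Cc2c(O)c(CC=C(C)C)c(O)c(C(=O)C(C)C)c2O)c(O)c1C | target

## Step count and least certain steps

Total: 12 steps. Longest linear sequence: 10 steps (steps 1–9 and 12); the pyranone branch (steps 10 and 11) joins in step 12.

**Step 8 (key step).** The most likely failure is protonation of the C5′ carbanion before it reaches the ester carbonyl, so that the sequence stops at O-arylation. Further risks are partial loss of the acetal groups at 125 °C in the presence of bifluoride and consumption of the aryne by the product phenoxide. The fallback sets out from carbamate 8 and gives up the aryne. The lithiated species 10 is generated as in step 6 and quenched with N-methoxy-N,2-dimethylpropanamide to give 3,5-bis(methoxymethoxy)-4-(3-methylbut-2-en-1-yl)-2-(2-methylpropanoyl)phenyl N-(propan-2-yl)carbamate F1. DBU and Et2NH in MeCN then remove the carbamate, and the route is rejoined at 17. The same carbon is addressed because the lithiation site of 8 is C5′. This fallback is two steps shorter than the aryne sequence from 8.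

**Step 12.** The most likely failure is redistribution of the methylene group. Quinone methide 26 may revert to 25, or be captured at an already substituted carbon of a second phloroglucinol with loss of an iminium ion, so that symmetrical material builds up while the weakly nucleophilic pyranone is left behind. The fallback sets out from 23 and returns at 27, with the electrophile placed on the other partner. 23 is aminomethylated with 24 to 3-[(dimethylamino)methyl]-6-ethyl-4-hydroxy-5-methyl-2H-pyran-2-one F2. On warming with 18 this loses dimethylamine to 6-ethyl-5-methyl-3-methylidene-2H-pyran-2,4(3H)-dione F3, a much stronger acceptor than 26, which is attacked by C1′ of 18, the better nucleophile of the two, to give 27 directly.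

**Step 6.** Three things may go wrong: attack of the silyl triflate on the acetal ethers during N-silylation, deprotonation of the benzylic–allylic CH2 in competition with ring lithiation, or an anionic Fries shift if the anion warms. The fallback runs from 7 to 14 without a carbamate and replaces steps 5–7. Ortho-bromination of 7 with NBS at low temperature gives 2-bromo-3,5-bis(methoxymethoxy)-4-(3-methylbut-2-en-1-yl)phenol F4. (Me3Si)2NH converts it into [2-bromo-3,5-bis(methoxymethoxy)-4-(3-methylbut-2-en-1-yl)phenoxy]trimethylsilane F5. Bromine–lithium exchange with n-BuLi at −78 °C triggers the 1,3 O-to-C silyl shift (retro-Brook) to the lithium salt of 13, which is triflated with Tf2O to 14.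

**Step 9.** The most likely failure is C-alkylation of the free carbon C1′ by the methoxymethyl cation or by formaldehyde released from the acetals (methylene-bridged self-condensation). On longer exposure, acid-induced closure of the prenyl group onto a flanking hydroxyl is also possible. The fallback sets out from 17, returns at 27 and also replaces step 12; it removes the free carbon before acid is applied, although the prenyl closure risk remains. Ortho-formylation of 17 (MgCl2, Et3N, paraformaldehyde, MeCN, reflux) gives 2-hydroxy-4,6-bis(methoxymethoxy)-5-(3-methylbut-2-en-1-yl)-3-(2-methylpropanoyl)benzaldehyde F6. A proline-catalysed Knoevenagel condensation with 23, run in the presence of the Hantzsch ester (reductive alkylation), gives 6-ethyl-4-hydroxy-3-{[2-hydroxy-4,6-bis(methoxymethoxy)-5-(3-methylbut-2-en-1-yl)-3-(2-methylpropanoyl)phenyl]methyl}-5-methyl-2H-pyran-2-one F7, the same compound as A7. Only then are the acetals cleaved with HCl in methanol, on a ring with no carbon left to alkylate.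

Further compounds

F1 | step 8 | 3,5-bis(methoxymethoxy)-4-(3-methylbut-2-en-1-yl)-2-(2-methylpropanoyl)phenyl N-(propan-2-yl)carbamate | CC(C)NC(=O)Oc1cc(OCOC)c(CC=C(C)C)c(OCOC)c1C(=O)C(C)C
F2 | step 12 | 3-[(dimethylamino)methyl]-6-ethyl-4-hydroxy-5-methyl-2H-pyran-2-one | CCc1oc(=O)c(CN(C)C)c(O)c1C
F3 | step 12 | 6-ethyl-5-methyl-3-methylidene-2H-pyran-2,4(3H)-dione | CCC1=C(C)C(=O)C(=C)C(=O)O1
F4 | step 6 | 2-bromo-3,5-bis(methoxymethoxy)-4-(3-methylbut-2-en-1-yl)phenol | Oc1cc(OCOC)c(CC=C(C)C)c(OCOC)c1Br
F5 | step 6 | [2-bromo-3,5-bis(methoxymethoxy)-4-(3-methylbut-2-en-1-yl)phenoxy]trimethylsilane | C[Si](C)(C)Oc1cc(OCOC)c(CC=C(C)C)c(OCOC)c1Br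
F6 | step 9 | 2-hydroxy-4,6-bis(methoxymethoxy)-5-(3-methylbut-2-en-1-yl)-3-(2-methylpropanoyl)benzaldehyde | CC(C)C(=O)c1c(O)c(C=O)c(OCOC)c(CC=C(C)C)c1OCOC
F7 | step 9 | 6-ethyl-4-hydroxy-3-{[2-hydroxy-4,6-bis(methoxymethoxy)-5-(3-methylbut-2-en-1-yl)-3-(2-methylpropanoyl)phenyl]methyl}-5-methyl-2H-pyran-2-one | CCc1oc(=O)c(Cc2c(O)c(C(=O)C(C)C)c(OCOC)c(CC=C(C)C)c2OCOC)c(O)c1C
A1 | alternative 1 | 2-{[3-(3-methylbut-2-en-1-yl)-5-(2-methylpropanoyl)-2,4,6-tris(prop-2-en-1-yloxy)phenyl]methyl}propanedioyl dichloride | O=C(Cl)C(Cc1c(OCC=C)c(CC=C(C)C)c(OCC=C)c(C(=O)C(C)C)c1OCC=C)C(=O)Cl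
A2 | alternative 1 | trimethyl(pent-2-en-3-yloxy)silane | CC=C(CC)O[Si](C)(C)C
A3 | alternative 1 | 6-ethyl-4-hydroxy-5-methyl-3-{[3-(3-methylbut-2-en-1-yl)-5-(2-methylpropanoyl)-2,4,6-tris(prop-2-en-1-yloxy)phenyl]methyl}-2H-pyran-2-one | CCc1oc(=O)c(Cc2c(OCC=C)c(CC=C(C)C)c(OCC=C)c(C(=O)C(C)C)c2OCC=C)c(O)c1C
A4 | alternative 2 | 1-[5,7-bis(methoxymethoxy)-6-(3-methylbut-2-en-1-yl)-2-(trimethylsilyloxy)-4H-chromen-8-yl]-2-methylpropan-1-one | C[Si](C)(C)OC1=CCc2c(O1)c(C(=O)C(C)C)c(OCOC)c(CC=C(C)C)c2OCOC
A5 | alternative 2 | 6-ethyl-2,2,5-trimethyl-4H-1,3-dioxin-4-one | CCC1=C(C)C(=O)OC(C)(C)O1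
A6 | alternative 2 | 2-methylpent-1-ene-1,3-dione | CCC(=O)C(C)=C=O
A7 | alternative 2 | 6-ethyl-4-hydroxy-3-{[2-hydroxy-4,6-bis(methoxymethoxy)-5-(3-methylbut-2-en-1-yl)-3-(2-methylpropanoyl)phenyl]methyl}-5-methyl-2H-pyran-2-one | CCc1oc(=O)c(Cc2c(O)c(C(=O)C(C)C)c(OCOC)c(CC=C(C)C)c2OCOC)c(O)c1C
A8 | alternative 3 | methyl 4-methyl-2-{[2,4,6-tris(methoxymethoxy)-3-(3-methylbut-2-en-1-yl)-5-(2-methylpropanoyl)phenyl]methyl}-3,5-dioxoheptanoate | CCC(=O)C(C)C(=O)C(Cc1c(OCOC)c(CC=C(C)C)c(OCOC)c(C(=O)C(C)C)c1OCOC)C(=O)OC
A9 | alternative 3 | 6-ethyl-4-hydroxy-5-methyl-3-{[2,4,6-tris(methoxymethoxy)-3-(3-methylbut-2-en-1-yl)-5-(2-methylpropanoyl)phenyl]methyl}-2H-pyran-2-one | CCc1oc(=O)c(Cc2c(OCOC)c(CC=C(C)C)c(OCOC)c(C(=O)C(C)C)c2OCOC)c(O)c1C
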